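## Structural features

The target is a daucane-type diester on a trans-fused hydroazulene. A cyclopentane (C1–C5) and a cycloheptene (C1, C5–C10, C8=C9) share the C1–C5 bond, and β denotes the face of the C1 methyl group throughout. C1 is quaternary (β-methyl), C2 carries an α-acetoxy group, C4 a β-hydroxyl and an α-isopropyl group, C5 an α-hydrogen, C6 an α-(4-hydroxybenzoyloxy) group and C8 a methyl group. The five stereocentres are contiguous (C2–C1–C5, with C4 and C6 both on C5), so each is set next to a crowded neighbour.

The fragile points are these:
- The tertiary C4 carbinol becomes an aldol (dehydration, retro-aldol) whenever C2 or C6 is a ketone.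
- There are two different esters and a free phenol.
- The C8=C9 alkene is β,γ to C6 and can slip into conjugation at the ketone stage.

The real difficulty is the quaternary C1 beside a trans ring fusion. It is combined with a 4-hydroxyl cis to C6 and a 2α-oxygen on the face that an external hydride, approaching anti to the methyl group, would not produce. The key step exploits C5: it lies between the oxygen-bearing carbons C4 and C6 and is bonded to quaternary C1. That is the pattern left by a 1,2-shift of C1 from C6 to C5 with C6 becoming a carbonyl carbon. Read backwards, the 5–7 system becomes a 1-methyl cis-decalin (ring B C1–C6, ring A C1/C6–C10, shared bond C1–C6), for which asymmetric annulation chemistry is mature.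

## Logic of the disconnections

**27 ⇒ 26 ⇒ 25.** The phenolic O–Si bond and then the O2–C(acetyl) bond are cut. They go first because the free phenol and the acetate tolerate hydride, enolate and Lewis-acid chemistry least. One ester and one protecting-group problem disappear. The forward steps must acylate a secondary hydroxyl beside the tertiary one at C4, and must remove silicon without touching two esters.

**25 ⇒ 24 ⇒ 23.** The C2–H bond is cut and the resulting carbonyl group is hidden as a ketal. The 2α-oxygen can only arise from hydride entering on the β face, and the 4β-hydroxyl, 1,3 to C2, can deliver it. One stereocentre is removed and C2 becomes an inert spectator for the whole earlier route. The forward steps need internal delivery next to the C1 methyl group, and an unmasking mild enough for an aldol.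

**23 ⇒ 19 + 22, and 22 ⇒ 20.** The O6–C(aroyl) bond is cut, and 22 is traced to 20 by removing silicon. This is the only convergent junction, and it separates the aromatic part from all skeletal chemistry. The forward esterification must find the hindered secondary 6α-hydroxyl and leave the tertiary one alone.

**19 ⇒ 18.** The C6–H bond is cut. The same 4β-hydroxyl, cis to C6 on the five-membered ring, can deliver hydride to the β face of the ketone. A stereocentre is exchanged for the carbonyl group that the key step produces. The reduction must be non-basic, since 18 is an aldol, a β,γ-enone and an epimerisable trans-fused ketone at once.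

**18 ⇒ 17.** The C1–C5 bond is cut and C1 is reconnected to C6; O6 returns to a hydroxyl and C5 receives a β-sulfonate. This is the strategic cut. Two awkward rings become two six-membered rings, and the trans fusion becomes a matter of inversion at C5. The demand is an all-β array (methyl, 6-OH, 5-leaving group, 4-OH) on a cis-decalin, together with a preference for migration of C1 over the equally aligned C3.

**17 ⇒ 16 ⇒ 15.** The O5–S bond and the C8–CH3 bond are cut. C5 bears the only secondary hydroxyl, so the leaving group needs no protecting groups. The methyl group is traced to an alkenyl sulfonate so that, during the preceding oxidation, C8=C9 is an electron-poor and unreactive alkene rather than a competing trisubstituted one. The coupling must tolerate three free hydroxyls.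

**15 ⇒ 13.** The C4–O and C5–O bonds are cut together. A suprafacial addition sets both centres in one step, and the 6β-hydroxyl can steer it to the β face. Two stereocentres are removed. The demand is hydrogen-bond delivery to a hindered trisubstituted alkene, syn to the allylic oxygen.

**13 ⇒ 11 ⇒ 10 ⇒ 9 ⇒ 8.** The O8–S bond, the O6–Si bond and the C7–H bond are cut, and finally the C6–O and C7–O bonds of the oxirane. The 6β-oxygen is traced to a conjugate oxidation of an enone, the classical entry to an oxygen cis to an angular methyl group. The demands are:
- β-face, α,β-selective epoxidation of a linear dienone;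
- reductive opening without loss of the tertiary allylic aldol hydroxyl;
- enolisation of the C8 ketone towards C9 only.

**8 ⇒ 7 ⇒ 6.** The C4=C5 π bond is removed and the C2 ketal is opened. The extra unsaturation is the only handle for oxygen at C4 and C5, and its introduction erases the C4 centre, so epimers converge. The forward steps need chemoselective ketalisation of the saturated ketone and γ,δ-dehydrogenation at a tertiary C–H.

**6 ⇒ 5 ⇒ 3 + 4.** The C6=C7 bond (aldol condensation) and the C1–C10 bond (Michael addition) are cut. The bicycle collapses to an achiral triketone whose enantiotopic carbonyl groups a chiral amine can tell apart. All later stereochemistry is relayed from the C1 centre set here, so the sense (R at C1) and level of induction are the demand.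

**3 ⇒ 1 + 2.** The C1–CH3 bond is cut, which leaves two commercial compounds. The forward step must alkylate on carbon rather than oxygen.

## Other disconnections considered

**Alternative 1:** The cut is the C1–CH3 bond, so the angular methyl group would arrive last.
- *Forward key step:* the bromomethyl(dimethyl)silyl ether A1 of a hydroazulen-4β-ol with a C1=C10–C9=C8 diene enters a tin hydride chain. The α-silyl radical should add to C1 in a 6-exo mode, and the C10–C9–C8 allyl radical should take hydrogen at its less hindered end, C10. The bridged oxasilacycle A2 would result, and its C–Si bond must still be replaced by C–H.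
- *In its favour:* the tether reaches only the β face, so C1 follows from C4 with a certainty at least equal to, and arguably better than, catalyst control in step 2. The medium is neutral, and the alkene ends where the target needs it.
- *Against it:* the step builds no ring, so A1, a 5–7 diene already holding C2, C4, C5 and C6, needs a ring synthesis of its own. The radical must attack the fully substituted diene terminus in competition with 7-endo attack and premature reduction. The site of hydrogen transfer rests on sterics alone. Protodesilylation of an unactivated alkyl–silicon bond needs hot basic fluoride or alkoxide, which forces both esters to come afterwards.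
- *Comparison:* on structure it settles one centre, where the chosen plan settles two rings and the fusion. On mechanism, kinetic selectivities of a chain reaction stand against a stereospecific concerted shift. On step economy it is expected to be longer once ring construction, tether handling and two protecting-group exchanges are counted.

**Alternative 2:** The cuts are C5–C6 and C1–C10.
- *Forward key step:* 2-lithio-1,3-dithiane A4 adds to C5 of the enantiopure 4-silyloxy-4-isopropyl-2-methylcyclopentenone A3. The C1 enolate is then alkylated in the same flask by the Z allylic iodide A5, giving the trans-2,3-disubstituted cyclopentanone A6.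
- *In its favour:* three fragments, two C–C bonds and two stereocentres (C5 and quaternary C1) come together in one operation. The anti relation of the two new substituents is the natural outcome of enolate alkylation. All ring carbons are then in place. In convergence it is clearly better than the chosen, largely linear plan.
- *Against it:* C5 is flanked by fully substituted C4, so 1,4-addition of a bulky anion must beat 1,2-addition. The nucleophile must enter syn to the silyloxy group and anti to isopropyl, a distinction between two groups of similar size. A3 is a β-silyloxy ketone whose C3 protons invite elimination by a basic reagent. The seven-membered ring remains to be closed (C6–C7, by a hindered dithiane anion), and A3 itself needs a multistep enantioselective preparation.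
- *Comparison:* structurally it leaves the medium ring unsolved, where the chosen plan gets it by ring expansion. Mechanistically it depends on two unproven facial and regiochemical preferences. On step count the two plans are probably close, with the alternative ahead only if the ring closure and the synthesis of A3 are short.

**Alternative 3:** The cut is C9–C10, made at the very end.
- *Forward key step:* the N-hydroxyphthalimide ester A7 of the C1 acetic acid chain, which carries a (Z)-alkenyl iodide at C9, is reduced at a cathode with nickel. Loss of CO2 gives the C10 radical, which is to be captured by the alkenylnickel species to close the ring and give A8. A8 has the constitution and configuration of 26.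
- *In its favour:* the conditions tolerate esters and a free tertiary alcohol. The position and geometry of the alkene are fixed by the iodide, and only a desilylation would follow. In functional-group tolerance and brevity of the endgame it is the equal of or better than the chosen plan.
- *Against it:* closure of a seven-membered ring by this coupling is thinly charted. The neopentyl C10 radical can cyclise 6-exo onto C8, abstract a nearby hydrogen or be reduced before nickel captures it. A7 is a fully substituted cyclopentane with a side-chain stereocentre at C6, and it must be assembled without the help of a second ring.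
- *Comparison:* on structure the difficulty is moved into the precursor rather than removed. On mechanism a radical–metal capture with several escape routes stands against a concerted shift whose one competitor is known in advance. On step economy the short endgame is likely to be outweighed by the long approach to A7.

Key step: step 12

Remark on the chemistry: 5, 6 and 7 are written as the isomer with isopropyl trans to the C1 methyl group; the other C4 epimer, should it form, is carried along because step 4 removes this centre.

## Steps

Step 1
Reactants: 1 5-isopropylcyclohexane-1,3-dione; 2 iodomethane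
Product: 3 5-isopropyl-2-methylcyclohexane-1,3-dione
Conditions: MeI, aq NaOH, dioxane–H2O, reflux
Reagents that add atoms: iodomethane (2), CI
Why: C-alkylation of the stabilised enolate of a cyclic 1,3-dione; in water the enolate oxygens are hydrogen-bonded, which favours attack through carbon, as in the standard preparation of 2-methyl-1,3-diones.

Step 2
Reactants: 3 5-isopropyl-2-methylcyclohexane-1,3-dione; 4 methyl vinyl ketone
Product: 6 (3S,8aR)-3-isopropyl-8a-methyl-3,4,8,8a-tetrahydronaphthalene-1,6(2H,7H)-dione, via triketone 5 (not isolated)
Conditions: 4, Et3N (1 mol %), neat, rt; volatiles off; N-Ts-(Ra)-BINAM-D-prolinamide (2 mol %), PhCO2H (1 mol %), neat, rt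
Reagents that add atoms: none
Why: Michael addition, then enamine-catalysed intramolecular aldol condensation (asymmetric Robinson annulation of the Hajos–Parrish–Eder–Sauer–Wiechert type), in which the catalyst distinguishes the enantiotopic ring carbonyls of achiral 5 and so sets C1. The D-proline series is chosen because the L series is associated with the S enedione of the parent system and R is needed here. Axial Michael attack should favour the cis triketone and hence 4α-isopropyl in 6.

Step 3
Reactants: 6 enedione
Product: 7 C2 ethylene ketal of 6 (enone C8(=O)–C7=C6 kept)
Conditions: HOCH2CH2OH, p-TsOH, 4 Å MS, rt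
Reagents that add atoms: ethylene glycol, OCCO
Why: Chemoselective ketalisation: the saturated C2 ketone reacts faster than the conjugated carbonyl, as with the parent Wieland–Miescher ketone, and a short time at room temperature avoids alkene migration.

Step 4
Reactants: 7 enone ketal
Product: 8 linear dienone C8(=O)–C7=C6–C5=C4(iPr), C2 ketal, 1β-methyl
Conditions: chloranil, t-BuOH, reflux
Reagents that add atoms: none
Why: Quinone dehydrogenation of a 4-en-3-one type enone to the 4,6-dienone type: chloranil removes the tertiary allylic hydride at C4 from the extended dienol, a process known for δ-alkyl-substituted steroidal enones. The C4 centre disappears, so both epimers converge.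

Step 5
Reactants: 8 linear dienone
Product: 9 6β,7β-epoxy-4-en-8-one, C2 ketal
Conditions: 30% H2O2, NaOH (cat.), MeOH, 0 °C
Reagents that add atoms: hydrogen peroxide, OO
Why: Weitz–Scheffer epoxidation: hydroperoxide should add 1,4 at C6 rather than 1,6 at the isopropyl-shielded C4, and then close onto C7. Delivery cis to the angular methyl group is the usual sense for 10-methyloctalones and steroidal 4-en-3-ones and sets C6 (β).

Step 6
Reactants: 9 epoxy enone
Product: 10 cis-fused 6β-hydroxy-4-en-8-one, C2 ketal
Conditions: SmI2 (2.2 equiv), THF–MeOH, −90 °C
Reagents that add atoms: none
Why: Single-electron reduction of an α,β-epoxy ketone cleaves the C7–O bond α to the carbonyl, methanol protonates the enolate and the C6–O bond is untouched, so the configuration is retained. The cold neutral medium spares the dehydration-prone tertiary allylic aldol, which is used crude.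

Step 7
Reactants: 10 hydroxy ketone
Product: 11 6β-trimethylsilyl ether of 10
Conditions: TMS-imidazole, CH2Cl2, 0 °C
Reagents that add atoms: N-(trimethylsilyl)imidazole, C[Si](C)(C)n1ccnc1
Why: Silylation of a hindered tertiary alcohol with a powerful, essentially neutral silyl donor; it removes the acidic proton and blocks retro-aldol cleavage before enolate chemistry.

Step 8
Reactants: 11 silyloxy ketone
Product: 13 6β-hydroxy-4,8-dien-8-yl triflate (C2 ketal), via silylated enol triflate 12 (not isolated)
Conditions: LDA, THF, −78 °C; N-(5-chloro-2-pyridyl)triflimide; then TBAF–AcOH, 0 °C
Reagents that add atoms: N-(5-chloro-2-pyridyl)bis(trifluoromethanesulfonimide), FC(F)(F)S(=O)(=O)N(c1ccc(Cl)cn1)S(=O)(=O)C(F)(F)F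
Why: Kinetic deprotonation of a ketone of the 3,3-disubstituted cyclohexanone type goes to the methylene remote from the fully substituted carbon (C9, not neopentyl C7), and O-triflation freezes the C8=C9 regiochemistry. Buffered fluoride then frees the 6-hydroxyl needed in step 9. Any C7 enolate would expel silanolate and return 8, which can be recycled.

Step 9
Reactants: 13 hydroxy dienyl triflate
Product: 15 4β,5β,6β-triol 8-enol triflate (C2 ketal), via osmate ester 14 (not isolated)
Conditions: OsO4 (1.05 equiv), TMEDA, CH2Cl2, −78 → −20 °C; then aq Na2SO3, THF, 50 °C
Reagents that add atoms: osmium tetroxide, O=[Os](=O)(=O)=O; TMEDA (held only in 14), CN(C)CCN(C)C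
Why: Hydrogen-bond-directed dihydroxylation: the OsO4·TMEDA complex accepts a hydrogen bond from the 6β-hydroxyl and adds suprafacially to the β (convex) face of C4=C5, setting C4 and C5 cis to O6. The enol triflate alkene is electron-poor and only homoallylic to the hydroxyl, so it should be left alone; this is the reason the C8 methyl group is introduced after this step and not before.

Step 10
Reactants: 15 triol triflate
Product: 16 4β,5β,6β-triol with C8 methyl and C8=C9 (C2 ketal)
Conditions: Me2Zn (6 equiv), Pd(PPh3)4 (5 mol %), THF, 0 → 45 °C
Reagents that add atoms: dimethylzinc, C[Zn]C
Why: Negishi coupling of an alkenyl triflate with retention of the alkene position; the three hydroxyls are only converted to zinc alkoxides by the excess reagent and return on work-up.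

Step 11
Reactants: 16 triol
Product: 17 4β,6β-dihydroxy-5β-mesyloxy-4α-isopropyl-1β,8-dimethyl cis-decal-8-ene, C2 ketal
Conditions: MsCl (1.1 equiv), Et3N, CH2Cl2, −20 °C
Reagents that add atoms: methanesulfonyl chloride, CS(=O)(=O)Cl
Why: Sulfonylation of the only secondary hydroxyl; at low temperature and with little excess the two tertiary carbinols stay free, and being cis to O5 they cannot close an epoxide. The product is used without chromatography.

Step 12
Reactants: 17 diol mesylate
Product: 18 trans-fused 4β-hydroxy-4α-isopropyl-1β,8-dimethylhydroazul-8-en-6-one, C2 ketal
Conditions: Et2AlCl (3 equiv), CH2Cl2, −78 → −30 °C; aq Rochelle salt, pH 7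
Reagents that add atoms: none
Why: Et2AlCl first turns the two tertiary hydroxyls into aluminium alkoxides (loss of ethane) and a further equivalent binds the sulfonate, so push from O6 and pull on O5 drive a concerted suprafacial 1,2-shift of C1 from C6 to C5 while C6 becomes the carbonyl carbon; this is a semipinacol rearrangement of a β-mesyloxy alcohol, the organoaluminium version of the long-known decalin-1,2-diol monosulfonate to hydroazulenone rearrangement. No chain end attacks anything, so no exo or endo closure mode applies: the bond common to both rings moves from C1–C6 to C1–C5, which contracts ring B to the cyclopentane C1–C5 and enlarges ring A to the cycloheptene C1/C5–C10 in one event. The one new stereocentre, C5, is fixed by the stereospecificity of the shift: C1 enters anti to the departing β-mesylate (inversion), H5 ends up α and anti to the C1 methyl (trans fusion), C1 migrates with retention and C4 is untouched, so the 4β-hydroxyl stays cis to C6. The geometry is present in the favoured chair of ring B (isopropyl and mesylate equatorial, 4-OH and 6-OH axial, possibly clamped by one aluminium), in which C5–O is antiperiplanar to C6–C1. Epoxide formation is excluded because both flanking oxygens are cis to the leaving group. The selectivity to be won is C1 (from C6) against C3 (from C4), since C4–C3 is equally well aligned: C1 is a tertiary-alkyl and C3 a primary-alkyl migrating group, the C1–C6 bond joins two fully substituted carbons and is the more strained and better σ-donor, and the pull-dominated Lewis-acid regime, with more positive charge on the migrating carbon, should widen this gap compared with a bare alkoxide. The cold non-basic medium holds 18 as a chelated aluminium aldolate until the buffered quench, which guards against retro-aldol cleavage, dehydration, epimerisation at C5 and drift of C8=C9 into conjugation, all of which an alkoxide base would invite.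

Step 13
Reactants: 18 hydroxy ketone
Product: 19 4β,6α-diol (C2 ketal)
Conditions: Me4NBH(OAc)3, MeCN–AcOH, −30 °C
Reagents that add atoms: none
Why: Evans–Saksena reduction: the 4β-hydroxyl exchanges onto boron and hydride is delivered internally to the β face of C6 through a six-membered array, giving the 6α-alcohol. The reagent is too weak to reduce the ketone externally, and the acidic medium avoids enolate chemistry.

Step 14
Reactants: 20 4-hydroxybenzoic acid
Product: 22 4-(tert-butyldimethylsilyloxy)benzoic acid, via bis-silyl derivative 21 (not isolated)
Conditions: TBSCl (2.3 equiv), imidazole, DMF, rt; then AcOH–THF–H2O, rt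
Reagents that add atoms: tert-butyldimethylsilyl chloride, CC(C)(C)[Si](C)(C)Cl
Why: Exhaustive silylation followed by selective hydrolysis of the far more labile silyl ester; the aryl silyl ether is stable to dilute acetic acid.

Step 15
Reactants: 19 diol; 22 protected acid
Product: 23 6α-[4-(tert-butyldimethylsilyloxy)benzoate] of 19
Conditions: DCC, DMAP, CH2Cl2, rt
Reagents that add atoms: none
Why: Steglich esterification; the acylpyridinium species reaches the secondary 6α-hydroxyl, whereas the tertiary 4-hydroxyl is inert under these conditions.

Step 16
Reactants: 23 ester ketal
Product: 24 2-ketone (4β-OH, 6α-aroyloxy)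
Conditions: PPTS, acetone–H2O, 45 °C
Reagents that add atoms: water, O
Why: Acid-catalysed ketal hydrolysis; a ketal on a five-membered ring ionises more readily than on the earlier six-membered ring, so a weak acid should suffice and the tertiary aldol hydroxyl, the aryl silyl ether and the alkene are spared. The ketone is reduced without delay.

Step 17
Reactants: 24 hydroxy ketone
Product: 25 2α-alcohol
Conditions: Me4NBH(OAc)3, MeCN–AcOH, −20 °C → rt
Reagents that add atoms: none
Why: Second Evans–Saksena reduction: boron bound to the 4β-oxygen reaches C2 across the cyclopentane (a bicyclo[3.2.1]-like array) and delivers hydride to the β face, giving the 2α-alcohol that external hydride would not give. Since the reagent does not reduce unassisted ketones readily, the contra-steric pathway has little competition.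

Step 18
Reactants: 25 diol ester
Product: 26 2α-acetate
Conditions: Ac2O, DMAP (cat.), pyridine, 0 °C → rt
Reagents that add atoms: acetic anhydride, CC(=O)OC(C)=O
Why: DMAP-catalysed acetylation of the only secondary hydroxyl; the tertiary 4-hydroxyl does not react under these conditions.

Step 19
Reactants: 26 silyl ether
Product: 27 target, 2α-acetoxy-4β-hydroxy-6α-(4-hydroxybenzoyloxy)-4α-isopropyl-1β,8-dimethyl-trans-hydroazul-8-ene
Conditions: TBAF, AcOH, THF, 0 °C
Reagents that add atoms: none
Why: Fluoride cleavage of an aryl silyl ether, which is fast because phenoxide is a good leaving group on silicon; the acetic acid buffer keeps the medium from hydrolysing or transposing the two esters.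

## Compound list

1 | 5-isopropylcyclohexane-1,3-dione | CC(C)C1CC(=O)CC(=O)C1 | starting material
2 | iodomethane | CI | starting material
3 | 5-isopropyl-2-methylcyclohexane-1,3-dione | CC1C(=O)CC(C(C)C)CC1=O | intermediate
4 | methyl vinyl ketone | CC(=O)C=C | starting material
5 | cis-5-isopropyl-2-methyl-2-(3-oxobutyl)cyclohexane-1,3-dione (chain and isopropyl on the same face; achiral) | C[C@]1(CCC(C)=O)C(=O)C[C@@H](C(C)C)CC1=O | intermediate
6 | (3S,8aR)-3-isopropyl-8a-methyl-3,4,8,8a-tetrahydronaphthalene-1,6(2H,7H)-dione (C2 and C8 ketones, C6=C7, 1β-methyl, 4α-isopropyl) | C[C@@]12CCC(=O)C=C1C[C@H](C(C)C)CC2=O | intermediate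
7 | C2 ethylene ketal of 6 | C[C@@]12CCC(=O)C=C1C[C@H](C(C)C)CC23OCCO3 | intermediate
8 | linear 4,6-dien-8-one, 4-isopropyl, 1β-methyl, C2 ketal | C[C@@]12CCC(=O)C=C1C=C(C(C)C)CC23OCCO3 | intermediate
9 | 6β,7β-epoxy-4-en-8-one, C2 ketal | C[C@@]12CCC(=O)[C@H]3O[C@@]13C=C(C(C)C)CC24OCCO4 | intermediate
10 | cis-fused 6β-hydroxy-4-en-8-one, C2 ketal | C[C@@]12CCC(=O)C[C@]1(O)C=C(C(C)C)CC23OCCO3 | intermediate
11 | 6β-trimethylsilyl ether of 10 | C[C@@]12CCC(=O)C[C@]1(O[Si](C)(C)C)C=C(C(C)C)CC23OCCO3 | intermediate
12 | 8-enol triflate (C8=C9) of 11 | C[C@@]12CC=C(OS(=O)(=O)C(F)(F)F)C[C@]1(O[Si](C)(C)C)C=C(C(C)C)CC23OCCO3 | intermediate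
13 | 6β-hydroxy-4,8-dien-8-yl triflate, C2 ketal | C[C@@]12CC=C(OS(=O)(=O)C(F)(F)F)C[C@]1(O)C=C(C(C)C)CC23OCCO3 | intermediate
14 | cyclic 4β,5β-osmate(VI) ester of 13, TMEDA bound to osmium | C[C@@]12CC=C(OS(=O)(=O)C(F)(F)F)C[C@]1(O)[C@H]3O[Os](=O)(=O)O[C@@]3(C(C)C)CC24OCCO4.CN(C)CCN(C)C | intermediate
15 | 4β,5β,6β-triol 8-enol triflate, C2 ketal | C[C@@]12CC=C(OS(=O)(=O)C(F)(F)F)C[C@]1(O)[C@@H](O)[C@](O)(C(C)C)CC23OCCO3 | intermediate
16 | 4β,5β,6β-triol, 8-methyl, C8=C9, C2 ketal | C[C@@]12CC=C(C)C[C@]1(O)[C@@H](O)[C@](O)(C(C)C)CC23OCCO3 | intermediate
17 | cis-decalin 4β,6β-diol 5β-mesylate, C2 ketal | C[C@@]12CC=C(C)C[C@]1(O)[C@@H](OS(C)(=O)=O)[C@](O)(C(C)C)CC23OCCO3 | intermediate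
18 | trans-fused 4β-hydroxyhydroazul-8-en-6-one, C2 ketal | C13(OCCO3)C[C@@](O)(C(C)C)[C@@H]2C(=O)CC(C)=CC[C@@]12C | intermediate
19 | 4β,6α-diol, C2 ketal | C13(OCCO3)C[C@@](O)(C(C)C)[C@@H]2[C@@H](O)CC(C)=CC[C@@]12C | intermediate
20 | 4-hydroxybenzoic acid | OC(=O)c1ccc(O)cc1 | starting material
21 | tert-butyldimethylsilyl 4-(tert-butyldimethylsilyloxy)benzoate | CC(C)(C)[Si](C)(C)Oc1ccc(cc1)C(=O)O[Si](C)(C)C(C)(C)C | intermediate
22 | 4-(tert-butyldimethylsilyloxy)benzoic acid | CC(C)(C)[Si](C)(C)Oc1ccc(cc1)C(=O)O | intermediate
23 | 6α-[4-(TBSO)benzoate] of 19 | C13(OCCO3)C[C@@](O)(C(C)C)[C@@H]2[C@@H](OC(=O)c3ccc(O[Si](C)(C)C(C)(C)C)cc3)CC(C)=CC[C@@]12C | intermediate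
24 | 2-ketone, 4β-OH, 6α-[4-(TBSO)benzoate] | O=C1C[C@@](O)(C(C)C)[C@@H]2[C@@H](OC(=O)c3ccc(O[Si](C)(C)C(C)(C)C)cc3)CC(C)=CC[C@@]12C | intermediate
25 | 2α-alcohol | O[C@H]1C[C@@](O)(C(C)C)[C@@H]2[C@@H](OC(=O)c3ccc(O[Si](C)(C)C(C)(C)C)cc3)CC(C)=CC[C@@]12C | intermediate
26 | 2α-acetate, phenol as TBS ether | CC(=O)O[C@H]1C[C@@](O)(C(C)C)[C@@H]2[C@@H](OC(=O)c3ccc(O[Si](C)(C)C(C)(C)C)cc3)CC(C)=CC[C@@]12C | intermediate
27 | CNP0275279.1 | CC(=O)O[C@H]1C[C@@](O)(C(C)C)[C@@H]2[C@@H](OC(=O)c3ccc(O)cc3)CC(C)=CC[C@@]12C | target

## Step count and least certain steps

Total: 19 steps. Longest linear sequence: 18 steps (steps 1–13 and 15–19); step 14 is the side branch.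

**Step 12 (key step).**
- *Risk:* the most likely failure is the competing shift of C3 from C4, which contracts ring B alone. The C4–C3 bond is as well aligned with the mesylate as C6–C1, and O4 pushes as well as O6. Lesser risks are ionisation of the ketal by the Lewis acid and dehydration or epimerisation of the aldol during work-up.
- *Fallback:* it sets out from 17 and returns at 18, and it removes the competitor instead of out-running it. The less hindered of the two tertiary hydroxyls (O4 is flanked by a methylene and a methine, O6 by a quaternary carbon) is silylated with TESOTf and 2,6-lutidine at −78 °C to give the 4-O-triethylsilyl mesylate F1. Only O6 can then be deprotonated, and one equivalent of KHMDS in THF (−78 → 0 °C, short contact) triggers the alkoxide-driven shift to the 4-O-triethylsilyl hydroazulenone F2. The silyl ether in F2 also blocks retro-aldol cleavage. HF·pyridine then gives 18.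

**Step 9.**
- *Risk:* poor facial selectivity, if the usual undirected attack anti to the allylic oxygen wins because the 6-hydroxyl is tied up in a hydrogen bond to the ketal. Slow addition to the hindered alkene is also possible, and attack on the enol triflate could then begin on warming.
- *Fallback:* it sets out from 13 and returns at 15, using a Woodward cis-hydroxylation (I2, AgOAc, wet AcOH). This places the diol on the face opposite to the one the electrophile prefers: anti iodo-acetoxylation, internal displacement of iodide and hydrolysis. It should give the 4β-acetoxy-5β,6β-diol F3 (drawn with the ester on the axial tertiary oxygen). DIBAL-H at −78 °C removes the acetate and gives 15.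

**Step 5.**
- *Risk:* loss of regiocontrol (1,6-addition and oxidation of C4=C5), or attack from the α face, which would invert the whole relay.
- *Fallback:* it sets out from 8 and returns at 9. Luche reduction gives the pseudo-equatorial 8β-dienol F4. VO(acac)2/t-BuOOH epoxidises the alkene next to the carbinol on the hydroxyl-bearing face to give the 6β,7β-epoxy-8β-alcohol F5. Dess–Martin oxidation restores the ketone.

**Step 8.**
- *Risk:* enolisation towards C7 (the cis-fused ketone and the inductive effect of O6 both work in that direction), followed by β-elimination. Enolate equilibration before trapping and erosion of the triflate during the fluoride stage are also possible.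
- *Fallback:* it sets out from 10, skips 11 and 12 and returns at 13. Two equivalents of LDA generate the alkoxide–enolate dianion, in which the oxide cannot leave and repels deprotonation at C7. One equivalent of N-phenyltriflimide then traps the enolate oxygen. No compound outside the list is made.

**Step 17.**
- *Risk:* no reaction, because the β face of C2 lies next to the C1 methyl group, or slow external reduction from the α face on warming, which erodes the configuration at C2.
- *Fallback:* it sets out from 24 and returns at 26 by accepting the steric bias. NaBH4 in MeOH at 0 °C should give the 2β-alcohol F6, and a Mitsunobu reaction with acetic acid as the pronucleophile inverts C2 and installs the acetate in the same step.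

## Further compounds

F1 | step 12 | 4-O-triethylsilyl ether of 17 | C[C@@]12CC=C(C)C[C@]1(O)[C@@H](OS(C)(=O)=O)[C@](O[Si](CC)(CC)CC)(C(C)C)CC23OCCO3
F2 | step 12 | 4-O-triethylsilyl ether of 18 | C13(OCCO3)C[C@@](O[Si](CC)(CC)CC)(C(C)C)[C@@H]2C(=O)CC(C)=CC[C@@]12C
F3 | step 9 | 4β-acetoxy-5β,6β-diol 8-enol triflate, C2 ketal | C[C@@]12CC=C(OS(=O)(=O)C(F)(F)F)C[C@]1(O)[C@@H](O)[C@](OC(C)=O)(C(C)C)CC23OCCO3
F4 | step 5 | 8β-hydroxy-4,6-diene, C2 ketal | C[C@@]12CC[C@@H](O)C=C1C=C(C(C)C)CC23OCCO3
F5 | step 5 | 6β,7β-epoxy-8β-hydroxy-4-ene, C2 ketal | C[C@@]12CC[C@@H](O)[C@H]3O[C@@]13C=C(C(C)C)CC24OCCO4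
F0 | step 8 | none | none
F6 | step 17 | 2β-alcohol (C2 epimer of 25) | O[C@@H]1C[C@@](O)(C(C)C)[C@@H]2[C@@H](OC(=O)c3ccc(O[Si](C)(C)C(C)(C)C)cc3)CC(C)=CC[C@@]12C
A1 | alternative 1 | bromomethyl(dimethyl)silyl ether of the hydroazulene 1(10),8-dien-4β-ol (2α-OPMB, 6α-OTBS) | COc1ccc(cc1)CO[C@H]1C[C@@](O[Si](C)(C)CBr)(C(C)C)[C@@H]2[C@@H](O[Si](C)(C)C(C)(C)C)CC(C)=CC=C12
A2 | alternative 1 | bridged oxasilacycle carrying quaternary C1 | COc1ccc(cc1)CO[C@H]1C[C@]2(C(C)C)O[Si](C)(C)C[C@]13CC=C(C)C[C@H](O[Si](C)(C)C(C)(C)C)[C@@H]23
A3 | alternative 2 | 4-isopropyl-2-methyl-4-(triethylsilyloxy)cyclopent-2-enone | O=C1C[C@@](O[Si](CC)(CC)CC)(C(C)C)C=C1C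
A4 | alternative 2 | 2-lithio-1,3-dithiane | [Li]C1SCCCS1
A5 | alternative 2 | (Z)-4-iodo-2-methylbut-2-enyl tert-butyldimethylsilyl ether | IC/C=C(\CO[Si](C)(C)C(C)(C)C)C
A6 | alternative 2 | trans-2,3-disubstituted cyclopentanone with C6 dithiane and C7–C10 chain | O=C1C[C@@](O[Si](CC)(CC)CC)(C(C)C)[C@H](C2SCCCS2)[C@@]1(C)C/C=C(\CO[Si](C)(C)C(C)(C)C)C
A7 | alternative 3 | N-hydroxyphthalimide ester of the C1 acetic acid with (Z)-C9 alkenyl iodide | CC(=O)O[C@H]1C[C@@](O)(C(C)C)[C@H]([C@@H](OC(=O)c2ccc(O[Si](C)(C)C(C)(C)C)cc2)C/C(C)=C\I)[C@@]1(C)CC(=O)ON1C(=O)c2ccccc2C1=O
A8 | alternative 3 | target as phenolic TBS ether | CC(=O)O[C@H]1C[C@@](O)(C(C)C)[C@@H]2[C@@H](OC(=O)c3ccc(O[Si](C)(C)C(C)(C)C)cc3)CC(C)=CC[C@@]12C
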